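The final ring is made by forming the lactone O10–C9a bond of ring B (depsidone numbering) from a C9a–H bond. Ring B carries its free C7 hydroxyl para to C9a, so it is a hydroquinone mono-ester. Two-electron oxidation of that phenol by iodine(III) should let the C11 carboxylic acid of ring A add to C9a; loss of the C9a proton then re-aromatises and closes the seven-membered ring in one operation. The precursor is the 2-aryloxybenzoic acid 16: a fully decorated ring A (C1 O-MOM, C2 prenyl, C3/C4 pyran, C11 acid) joined through O5 to an 8-hydroxy-2,2-dimethylchromen-6-yl ring B with C9a–H free.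

Key step: step 8

Remark 1: the target has no stereocentre, so no stereocontrol is required anywhere in the route.
Remark 2: C6 and C9a are both ortho to C5a, so the ring-A carboxyl group can reach either carbon; para selectivity in step 8 is an electronic and steric matter, not a geometric one, and is treated as the main risk.
Remark 3: the Grignard reagent 2 and the carbonate 8 are taken as purchased reagents.
Remark 4: ring A is assembled so that each substituent is placed at the only open position (no selective protection of two similar hydroxyls is needed). Intermediates are numbered as benzoates or chromenes; the target is numbered as a depsidone.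

**Step 1**
Reactants: 1 5-bromo-2-hydroxy-3-methoxybenzaldehyde; 2 2-methylprop-1-en-1-ylmagnesium bromide
Product: 4 6-bromo-8-methoxy-2,2-dimethyl-2H-chromene, via benzylic allylic diol 3 (not isolated)
Conditions: 2 (2.5 equiv), THF, 0 °C to rt; aq. HCl quench; crude diol, p-TsOH·H2O (5 mol%), toluene, rt to 40 °C
Reagents that add atoms: none
Why: Grignard 1,2-addition to the aldehyde (one equivalent is spent on the phenol) gives the o-hydroxybenzyl allylic alcohol, which under acid ionises to the vinyl o-quinone methide/allyl cation and closes to the 2,2-dimethylchromene by oxa-6π cyclodehydration; the alkenyl Grignard should not exchange with the aryl bromide at 0 °C.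

**Step 2**
Reactants: 5 methyl 2,4,6-trihydroxybenzoate; 6 3-chloro-3-methylbut-1-yne
Product: 7 methyl 2,6-dihydroxy-4-[(2-methylbut-3-yn-2-yl)oxy]benzoate
Conditions: 6 (1.15 equiv), CuCl2·2H2O (1 mol%), DBU (1.2 equiv), MeCN, 0 °C
Reagents that add atoms: none
Why: copper-catalysed propargylic etherification of a phenoxide should occur at the para 4-OH, the most acidic hydroxyl and the only one not hydrogen-bonded to the ester, leaving a symmetric 2,6-diol.

**Step 3**
Reactants: 7 methyl 2,6-dihydroxy-4-[(2-methylbut-3-yn-2-yl)oxy]benzoate; 8 tert-butyl 2-methylbut-3-en-2-yl carbonate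
Product: 10 methyl 2-[(2-methylbut-3-en-2-yl)oxy]-4-[(2-methylbut-3-yn-2-yl)oxy]-6-(pivaloyloxy)benzoate, via tert-prenyl ether phenol 9 (not isolated)
Conditions: Pd(PPh3)4 (3 mol%), 8 (1.2 equiv), THF, 0 °C; then Et3N, DMAP (cat.), PivCl, 0 °C to rt
Reagents that add atoms: pivaloyl chloride, CC(C)(C)C(=O)Cl
Why: Tsuji–Trost O-allylation through the π-prenyl palladium complex should give the branched 1,1-dimethylallyl ether under kinetic control and stop at one of the two equivalent hydroxyls because the remaining one becomes chelated to the ester carbonyl; DMAP-catalysed acylation in the same flask then caps that hydroxyl as the pivalate.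

**Step 4**
Reactants: 10 methyl 2-[(2-methylbut-3-en-2-yl)oxy]-4-[(2-methylbut-3-yn-2-yl)oxy]-6-(pivaloyloxy)benzoate
Product: 12 methyl 7-hydroxy-2,2-dimethyl-8-(3-methylbut-2-en-1-yl)-5-(pivaloyloxy)-2H-chromene-6-carboxylate, via C-prenylated phenol 11 (not isolated)
Conditions: o-xylene (0.05 M), BHT (cat.), 105 °C; then 140 °C
Reagents that add atoms: none
Why: the aromatic Claisen rearrangement of the 1,1-dimethylallyl ether runs first and places a prenyl group on the only free ortho carbon of its oxygen; the slower propargyl Claisen/[1,5]-H shift/oxa-6π sequence then has a single ring CH left, so the chromene forms next to the pivalate oxygen and the regiochemistry is fixed by elimination.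

**Step 5**
Reactants: 12 methyl 7-hydroxy-2,2-dimethyl-8-(3-methylbut-2-en-1-yl)-5-(pivaloyloxy)-2H-chromene-6-carboxylate
Product: 14 methyl 5-hydroxy-7-(methoxymethoxy)-2,2-dimethyl-8-(3-methylbut-2-en-1-yl)-2H-chromene-6-carboxylate, via MOM ether pivalate 13 (not isolated)
Conditions: NaH, MOMCl, THF–DMF, 0 °C to rt; then MeOH, NaOMe, 40 °C; aq. NH4Cl
Reagents that add atoms: chloromethyl methyl ether (MOMCl), COCCl
Why: Williamson-type O-alkylation caps the only free phenol (the one liberated next to the prenyl group) as the MOM acetal, and methoxide transesterification (Zemplén-type) then removes the aryl pivalate to free the C5 hydroxyl next to the pyran carbon; the hindered pivalate should resist acyl transfer to the phenoxide and exchange at the methyl ester is degenerate.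

**Step 6**
Reactants: 14 methyl 5-hydroxy-7-(methoxymethoxy)-2,2-dimethyl-8-(3-methylbut-2-en-1-yl)-2H-chromene-6-carboxylate; 4 6-bromo-8-methoxy-2,2-dimethyl-2H-chromene
Product: 15 methyl 5-[(8-methoxy-2,2-dimethyl-2H-chromen-6-yl)oxy]-7-(methoxymethoxy)-2,2-dimethyl-8-(3-methylbut-2-en-1-yl)-2H-chromene-6-carboxylate
Conditions: 4 (1.5 equiv), CuI (20 mol%), picolinic acid (40 mol%), K3PO4, DMSO, 100 °C, Ar
Reagents that add atoms: none
Why: ligand-accelerated Ullmann diaryl ether coupling under conditions developed for ortho-substituted phenols should join the single free phenol to the aryl bromide, which has no ortho substituent; MOM, prenyl, chromene and ester groups tolerate phosphate base.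

**Step 7**
Reactants: 15 methyl 5-[(8-methoxy-2,2-dimethyl-2H-chromen-6-yl)oxy]-7-(methoxymethoxy)-2,2-dimethyl-8-(3-methylbut-2-en-1-yl)-2H-chromene-6-carboxylate
Product: 16 5-[(8-hydroxy-2,2-dimethyl-2H-chromen-6-yl)oxy]-7-(methoxymethoxy)-2,2-dimethyl-8-(3-methylbut-2-en-1-yl)-2H-chromene-6-carboxylic acid
Conditions: NaSEt (8 equiv), degassed DMF, 110 °C; cold dil. HCl to pH 4
Reagents that add atoms: none
Why: thiolate SN2 dealkylation should cleave both O-methyl groups in one operation, the di-ortho-substituted methyl ester and the single aryl methyl ether of ring B, whereas the MOM acetal carbon with an aryloxide leaving group, the prenyl group and the chromenes are poor targets for a soft nucleophile.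

**Step 8**
Reactants: 16 5-[(8-hydroxy-2,2-dimethyl-2H-chromen-6-yl)oxy]-7-(methoxymethoxy)-2,2-dimethyl-8-(3-methylbut-2-en-1-yl)-2H-chromene-6-carboxylic acid
Product: 18 1-O-(methoxymethyl)garcinisidone D, via 4-acyloxycyclohexadienone 17 (not isolated)
Conditions: PhI(OAc)2 (1.05 equiv), HFIP–CH2Cl2 (1:4), 0.005 M, −20 to 0 °C
Reagents that add atoms: none
Why: Proposed new method: ligand exchange of the ring-B C7 phenol at iodine(III) and departure of iodobenzene give an O-iodanyl phenol or phenoxonium ion with electrophilic character at C6, C8 and C9a; the tethered C11 carboxylic acid adds at the para carbon C9a to give dienone 17, which tautomerises at once because C9a carries hydrogen, restoring the C7 phenol. The closest known reaction types are iodine(III) dearomatising spirolactonisation of phenols bearing carboxylic acid chains and dehydrogenative lactonisation of 2-arylbenzoic acids. The seven-membered lactone closes by capture of the cationic sp2 carbon C9a by the carboxyl oxygen (formally 7-endo with respect to the C5a–C9a π bond), and no stereocentre results. The selectivity needed is para (C9a) over ortho (C6) capture, and it rests on the usual para preference for nucleophile capture when the para carbon bears hydrogen and on shielding of C6 and C8 by the bulky O7–I(Ph)OAc group. Chemoselectivity for ring B is secured by the MOM cap on C1 (no second phenol), the non-nucleophilic fluoroalcohol that suppresses external attack at the alkoxy-bearing C8, and one equivalent of oxidant at low temperature and high dilution; the p-acyloxyphenol product is harder to oxidise than 16, which limits quinone formation.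

**Step 9**
Reactants: 18 1-O-(methoxymethyl)garcinisidone D
Product: 19 garcinisidone D
Conditions: NaHSO4·SiO2, CH2Cl2, rt
Reagents that add atoms: none
Why: mild heterogeneous Brønsted-acid acetal cleavage should remove the phenolic MOM ether, which is activated by the adjacent lactone carbonyl, under conditions too weak to cyclise the C2 prenyl group onto the new C1 hydroxyl or to open the lactone.

**Compound list**

1 | 5-bromo-2-hydroxy-3-methoxybenzaldehyde | COc1cc(Br)cc(C=O)c1O | starting material
2 | 2-methylprop-1-en-1-ylmagnesium bromide | CC(C)=C[Mg]Br | starting material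
3 | 4-bromo-2-(1-hydroxy-3-methylbut-2-en-1-yl)-6-methoxyphenol (racemic) | COc1cc(Br)cc(C(O)C=C(C)C)c1O | intermediate
4 | 6-bromo-8-methoxy-2,2-dimethyl-2H-chromene | COc1cc(Br)cc2C=CC(C)(C)Oc12 | intermediate
5 | methyl 2,4,6-trihydroxybenzoate | COC(=O)c1c(O)cc(O)cc1O | starting material
6 | 3-chloro-3-methylbut-1-yne | C#CC(C)(C)Cl | starting material
7 | methyl 2,6-dihydroxy-4-[(2-methylbut-3-yn-2-yl)oxy]benzoate | COC(=O)c1c(O)cc(OC(C)(C)C#C)cc1O | intermediate
8 | tert-butyl 2-methylbut-3-en-2-yl carbonate | C=CC(C)(C)OC(=O)OC(C)(C)C | starting material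
9 | methyl 2-hydroxy-6-[(2-methylbut-3-en-2-yl)oxy]-4-[(2-methylbut-3-yn-2-yl)oxy]benzoate | COC(=O)c1c(O)cc(OC(C)(C)C#C)cc1OC(C)(C)C=C | intermediate
10 | methyl 2-[(2-methylbut-3-en-2-yl)oxy]-4-[(2-methylbut-3-yn-2-yl)oxy]-6-(pivaloyloxy)benzoate | COC(=O)c1c(OC(=O)C(C)(C)C)cc(OC(C)(C)C#C)cc1OC(C)(C)C=C | intermediate
11 | methyl 2-hydroxy-3-(3-methylbut-2-en-1-yl)-4-[(2-methylbut-3-yn-2-yl)oxy]-6-(pivaloyloxy)benzoate | COC(=O)c1c(OC(=O)C(C)(C)C)cc(OC(C)(C)C#C)c(CC=C(C)C)c1O | intermediate
12 | methyl 7-hydroxy-2,2-dimethyl-8-(3-methylbut-2-en-1-yl)-5-(pivaloyloxy)-2H-chromene-6-carboxylate | COC(=O)c1c(OC(=O)C(C)(C)C)c2C=CC(C)(C)Oc2c(CC=C(C)C)c1O | intermediate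
13 | methyl 7-(methoxymethoxy)-2,2-dimethyl-8-(3-methylbut-2-en-1-yl)-5-(pivaloyloxy)-2H-chromene-6-carboxylate | COC(=O)c1c(OC(=O)C(C)(C)C)c2C=CC(C)(C)Oc2c(CC=C(C)C)c1OCOC | intermediate
14 | methyl 5-hydroxy-7-(methoxymethoxy)-2,2-dimethyl-8-(3-methylbut-2-en-1-yl)-2H-chromene-6-carboxylate | COC(=O)c1c(O)c2C=CC(C)(C)Oc2c(CC=C(C)C)c1OCOC | intermediate
15 | methyl 5-[(8-methoxy-2,2-dimethyl-2H-chromen-6-yl)oxy]-7-(methoxymethoxy)-2,2-dimethyl-8-(3-methylbut-2-en-1-yl)-2H-chromene-6-carboxylate | COC(=O)c1c(Oc3cc(OC)c4OC(C)(C)C=Cc4c3)c2C=CC(C)(C)Oc2c(CC=C(C)C)c1OCOC | intermediate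
16 | 5-[(8-hydroxy-2,2-dimethyl-2H-chromen-6-yl)oxy]-7-(methoxymethoxy)-2,2-dimethyl-8-(3-methylbut-2-en-1-yl)-2H-chromene-6-carboxylic acid (key-step precursor) | OC(=O)c1c(Oc3cc(O)c4OC(C)(C)C=Cc4c3)c2C=CC(C)(C)Oc2c(CC=C(C)C)c1OCOC | intermediate
17 | ring-B 4-acyloxycyclohexa-2,5-dienone tautomer of 18 (lactone closed, C9a sp3 with H, C7 ketone; racemic, transient) | CC(C)=CCc1c(OCOC)c2c(c3c1OC(C)(C)C=C3)OC1=CC(=O)C3=C(C1OC2=O)C=CC(C)(C)O3 | intermediate
18 | 1-O-(methoxymethyl)garcinisidone D (depsidone with C1 OMOM, C2 prenyl, 2,2-dimethylpyran rings fused at C3/C4 and C8/C9, C7 OH) | CC(C)=CCc1c(OCOC)c2c(c3c1OC(C)(C)C=C3)Oc1cc(O)c3c(c1OC2=O)C=CC(C)(C)O3 | intermediate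
19 | garcinisidone D | CC(C)=CCc1c(O)c2c(c3c1OC(C)(C)C=C3)Oc1cc(O)c3c(c1OC2=O)C=CC(C)(C)O3 | target

**Step count**

Total steps: 9. Longest linear sequence: 8 (steps 2 to 9, from 5); the ring-B branch adds step 1.

**Steps most likely to fail**

Step 8. The carboxyl group may be captured at the ortho carbon C6 instead of the para carbon C9a. The product may also be oxidised further to a quinone with loss of the acyl group, the electron-rich chromene and prenyl π systems may undergo single-electron oxidation, and the MOM acetal may solvolyse in the fluoroalcohol. The fallback uses known chemistry and sets out from 16. Teuber oxidation with Fremy's salt (KH2PO4 buffer, acetone–water, 0 °C) should convert the para-unsubstituted ring-B phenol into the ring-B p-quinone acid F1. Reduction with aqueous Na2S2O4 should then give the ring-B hydroquinone acid F2. Carbodiimide lactonisation (DCC, CH2Cl2, high dilution) can only engage the C9a hydroxyl, the one ortho to O5, and the sequence comes back to the route at 18.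

Step 6. The hindered, hydrogen-bonded phenoxide may couple too slowly, so that protodebromination of the aryl bromide or ester cleavage takes over. The fallback sets out from 4. Bromine–lithium exchange (n-BuLi, THF, −78 °C), borylation with B(OiPr)3 and mild acidic work-up should give (8-methoxy-2,2-dimethyl-2H-chromen-6-yl)boronic acid F3. Chan–Lam–Evans oxidative coupling of this aryl nucleophile with phenol 14 (Cu(OAc)2, pyridine, 4 Å sieves, air, CH2Cl2, rt) comes back to the route at 15.

Step 3. The etherification may lose its branched selectivity and give the linear prenyl ether, both hydroxyls may be etherified, or the tertiary allyl ether may rearrange before the acylation. The fallback sets out from 7. Direct C-prenylation with prenyl bromide and DBU in THF at 0 °C, at one of the two equivalent ring CH positions, should give methyl 2,6-dihydroxy-3-(3-methylbut-2-en-1-yl)-4-[(2-methylbut-3-yn-2-yl)oxy]benzoate F4. Acylation with bulky pivaloyl chloride (Et3N, CH2Cl2, −20 °C) should then select the hydroxyl remote from the prenyl group. This comes back to the route at 11, which is heated at 140 °C as in step 4 to reach 12.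

**Further compounds**

F1 | step 8 | 5-[(2,2-dimethyl-5,8-dioxo-5,8-dihydro-2H-chromen-6-yl)oxy]-7-(methoxymethoxy)-2,2-dimethyl-8-(3-methylbut-2-en-1-yl)-2H-chromene-6-carboxylic acid | CC(C)=CCc1c(OCOC)c(C(=O)O)c(OC2=CC(=O)C3=C(C2=O)C=CC(C)(C)O3)c2c1OC(C)(C)C=C2
F2 | step 8 | 5-[(5,8-dihydroxy-2,2-dimethyl-2H-chromen-6-yl)oxy]-7-(methoxymethoxy)-2,2-dimethyl-8-(3-methylbut-2-en-1-yl)-2H-chromene-6-carboxylic acid | CC(C)=CCc1c(OCOC)c(C(=O)O)c(Oc2cc(O)c3OC(C)(C)C=Cc3c2O)c2c1OC(C)(C)C=C2
F3 | step 6 | (8-methoxy-2,2-dimethyl-2H-chromen-6-yl)boronic acid | COc1cc(B(O)O)cc2C=CC(C)(C)Oc12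
F4 | step 3 | methyl 2,6-dihydroxy-3-(3-methylbut-2-en-1-yl)-4-[(2-methylbut-3-yn-2-yl)oxy]benzoate | COC(=O)c1c(O)cc(OC(C)(C)C#C)c(CC=C(C)C)c1O
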